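# Proposed total synthesis of CNP0137585.0 (a heptameric phlorethol)

## The problem

CNP0137585.0 is a linear phlorotannin: seven benzene rings, lettered A to G from the 2,4,6-trihydroxyphenyl end to the 3,4,5-trihydroxyphenoxy end, joined only by six diaryl ether oxygens. There is no C–C bond between rings and no stereocentre, so stereocontrol does not arise; the task is to put each oxygen on the right carbon. Rings C and E are identical 1,2-diaryloxy-3,4,5-trihydroxybenzenes, rings B and F identical 1,5-diaryloxy-3,4-dihydroxybenzenes, ring D is a 1,4-diaryloxy-3,5-dihydroxybenzene and ring G a 3,4,5-trihydroxyphenyl ether, so building blocks can be used twice. Of the twelve ring carbons that carry an ether oxygen, four are flanked by oxygen substituents on both sides (C2 of ring A, C6 of ring C, C4 of ring D, C6 of ring E); these are the positions where aryl C–O coupling is hardest. The eighteen free hydroxyl groups make the final compound electron-rich, air-sensitive in base and hard to purify, so they are masked as methyl ethers until the last step; these survive copper couplings, peracid and alkoxide. The diaryl ether bonds themselves are robust, which permits a Lewis-acid demethylation at the end. The enabling feature is ring A: it is a phloroglucinol whose ether carbon C2 lies between the hydroxylated carbons C1 and C3, so its keto tautomer is a 2-aryloxycyclohexane-1,3,5-trione, the cyclised form of a linear 3,5-dioxo diester with the aryloxy group on its central sp3 carbon. The most hindered ether of the molecule can therefore be made by SN2 chemistry at a saturated carbon, and ring A closed around it by a Claisen condensation.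

## Retrosynthesis

**32 from 31.** The eighteen O–CH3 bonds are cut last. Methyl ethers are the only protecting group present in the commercial ring building blocks and the only one needed. The forward reaction asks for exhaustive BBr3 demethylation without touching the six diaryl ethers.

**31 from 15 and 30.** The ether between C5 of ring B and the oxygen on C1 of ring C is cut. This is the only inner ether in which neither carbon is flanked on both sides (the bromide carbon of 15 has one ortho methoxy group, the phenol of 30 one ortho aryloxy group). It divides the molecule into a two-ring bromide and a five-ring phenol made in seven and eight steps. Cutting one ether further along would put a doubly flanked carbon into the fragment coupling. The forward reaction is an Ullmann etherification.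

**30 from 27 and 20, through 28.** The hydroxyl of 30 is traced back to the formyl group of aldehyde 28 (Baeyer–Villiger oxidation), and 28 is cut at the ether on C6 of ring C into phenol 27 and bromoaldehyde 20. The formyl group of 20 does two jobs: ortho to bromine it activates a carbon that is flanked on both sides, and after oxidation it becomes the hydroxyl exactly where the next ether is required. This couple-then-oxidise pair is the repeating unit of the five-ring fragment, and each ring comes from a commercial bromobenzaldehyde.

**27 from 23 and 24, through 25.** The same pair of operations introduces ring D: phenol 27 from aldehyde 25, and 25 from phenol 23 and bromide 24 by cutting the ether at C4 of ring D. Here the bromide sits between two methoxy groups and is activated only by the para formyl group; this is the hardest coupling of the route. The opposite polarity (ring D as the phenol) would need a ring E bromide next to a bulky aryloxy group and would leave no latent hydroxyl on ring D, so the cut is accepted as drawn.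

**23 from 19 and 20, through 21; 19 from 16 and 1, through 17.** Ring E comes from a second portion of 20 and phenol 19 (cut at C6 of ring E). Ring F comes from bromoaldehyde 1 and the ring G phenol 16 (cut at C5 of ring F). Both couplings use unhindered phenols. Compound 1 also supplies ring B.

**15 from 14, and 14 from 12.** The three methyl ethers of ring A are removed to triol 14, and a carboxyl group is put back to reach benzoate 12. The ester is what the ring construction leaves behind, and phloroglucinolcarboxylic acids lose CO2 readily, so its removal costs one step.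

**12 from 10 (key disconnection).** Ring A is opened at the bond between the ester-bearing carbon and the neighbouring hydroxylated carbon that is not adjacent to the ether carbon. This gives the symmetric triketide diester 10, in which the aryloxy group sits on the central carbon. The forward reaction is a Dieckmann-type Claisen cyclisation followed by enolisation; it replaces an aryl C–O coupling at a carbon between two oxygens. Because 10 is symmetric, either ketoester arm may act as the nucleophile.

**10 from 7 and 8.** The bond between the aryloxy carbon and one ketone carbon is cut, giving bis(silyl enol ether) 7 and methyl malonyl chloride 8. Placing the aryloxy carbon at the nucleophilic terminus is deliberate. A construction in which that carbon is the electrophilic centre twice (a doubly activated aryloxymalonyl unit) was weighed and dropped: a malonic acid with a free C–H loses CO2 as soon as one carboxyl is activated, and the mono-homologated intermediate would be a β-keto acid.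

**7 from 5; 5 from 3 and 4; 3 from 1.** Diene 7 is the double silyl enol ether of ketoester 5. The C–O bond of 5 is cut to phenol 3 and chloride 4; this is the SN2 step that makes the A–B ether. Phenol 3 comes from aldehyde 1 by Baeyer–Villiger oxidation. Ring B carries bromine from the start as its handle for the fragment coupling; the bromide is inert to every reagent on the way to 15.

## Roads not taken

**Alternative 1:** Ring C is made the double electrophile and both of its ether bonds are cut. In the forward direction the cationic cyclopentadienyl complex of divalent ruthenium with 1,2-dichloro-3,4,5-trimethoxybenzene, A1, would be attacked by the phenoxide of the AB phenol A2 at the chlorine next to the ring C–H. On warming, the phenoxide of 4-(benzyloxy)-3,5-dimethoxyphenol A3 would attack the second chlorine, giving the complexed ABCD tetramer A4, from which the metal is removed by photolysis.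
- Merits: two ethers, one of them at a doubly flanked carbon, are formed in one flask under mild, copper-free conditions, and ring D enters as a nucleophile.
- Weak points: the order of the two substitutions rests only on a steric difference between two chlorides on an arene that three methoxy donors deactivate even when complexed, and any leakage gives constitutional isomers of identical composition. A stoichiometric amount of ruthenium is needed for ring C and again for ring E. A2 still has to be made, so the ring A ether problem is untouched. The benzyl group on ring D adds a deprotection.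
- Comparison: this road is better in one respect. It has no counterpart to the coupling at a bromide between two methoxy groups (step 12), and it spends one flask where the chosen route spends four steps. Against this the chosen plan sets regiochemistry fixed by the position of a formyl group in a commercial building block, catalytic copper only, and no isomer separation.

**Alternative 2:** Ring E is built from a four-membered ring, with the cut at its C1–C2 bond. Thermolysis of the squarate-derived cyclobutenone A5 would open it to a dienylketene, whose 6π electrocyclisation and tautomerisation give the EFG phenol A6. A6 is the same compound as 23 of the chosen route.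
- Merits: every oxygen of the pentaoxygenated ring is placed by construction, the hindered E–F ether arises by addition–elimination on a vinylogous ester instead of an aryl coupling, and the hydroxyl appears where the next ether is needed.
- Weak points: A5 needs about four operations from a squaric ester once phenol 19 is in hand (aryloxy exchange, addition of a metallated enol ether to one of two different carbonyl groups, O-methylation, thermolysis), and the regiochemistry of that addition is not assured. The whole sequence would have to be repeated for ring C with a four-ring phenol.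
- Comparison: the chosen route reaches the identical compound from 19 in two steps (10 and 11). The coupling it avoids is the formyl-assisted one, the most dependable in the chosen plan. It offers nothing for ring A. It remains a sound reserve if the copper coupling at a flanked carbon were to fail generally.

**Alternative 3:** Three C–C bonds of ring B are cut. The pentacarbonylchromium carbene complex A7 (zerovalent chromium, carrying the ring A aryloxy group on the carbene carbon), the ring C aryl ethynyl ether A8 and one CO ligand would combine in a Dötz benzannulation to give the ABC phenol A9.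
- Merits: it is the most convergent way to the first three rings. Both ethers of ring B arrive on acyclic partners, so two aryl couplings are saved, and like the chosen plan it avoids any coupling at the ring A ether carbon.
- Weak points: aryloxycarbene complexes are far more electrophilic and labile than alkoxy ones, since aryloxide is a leaving group. Terminal aryl ynol ethers are sensitive, and heteroatom-substituted alkynes often leave the benzannulation manifold (cyclobutenones, double alkyne incorporation). Chromium is stoichiometric. A9 carries an ethyl ether, a free hydroxyl and a benzyl group that all need further handling before chain extension.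
- Comparison: on paper the convergence is better than that of the chosen plan. The chosen plan sets against it that ring A is made with classical carbonyl chemistry on stable, storable intermediates, at an early stage on cheap material.

Key step: step 5

## Route

Remark on the chemistry: the target has no stereocentre. Silyl enol ethers 6, 7 and 9 are expected as mixtures of double-bond isomers, and 11 as an enolisable racemate or diastereomer mixture. All these elements vanish on aromatisation, so their SMILES carry no stereodescriptors.

Step 1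
Reactants: 1 3-bromo-4,5-dimethoxybenzaldehyde
Product: 3 3-bromo-4,5-dimethoxyphenol, via aryl formate 2 (not isolated)
Conditions: mCPBA, CH2Cl2, rt; then K2CO3 (cat.), MeOH, rt
Reagents that add atoms: mCPBA (3-chloroperoxybenzoic acid), O=C(OO)c1cccc(Cl)c1
Why: Baeyer–Villiger oxidation of an electron-rich benzaldehyde (Dakin-type); the para methoxy group favours aryl over hydride migration, and catalytic carbonate in methanol transesterifies formate 2 to the phenol. The aryl bromide and methyl ethers are inert.

Step 2
Reactants: 3 3-bromo-4,5-dimethoxyphenol; 4 methyl 4-chloro-3-oxobutanoate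
Product: 5 methyl 4-(3-bromo-4,5-dimethoxyphenoxy)-3-oxobutanoate
Conditions: NaH (2.2 equiv), THF, 0 °C to rt; aq. HCl
Reagents that add atoms: none
Why: Williamson-type SN2 displacement; two equivalents of NaH give the phenoxide of 3 and the enolate of 4, the enolate shields the ketone and C2 of 4, and the phenoxide displaces the primary chloride at C4, a standard route to 4-aryloxyacetoacetates.

Step 3
Reactants: 5 methyl 4-(3-bromo-4,5-dimethoxyphenoxy)-3-oxobutanoate
Product: 7 4-(3-bromo-4,5-dimethoxyphenoxy)-1-methoxy-1,3-bis(trimethylsilyloxy)buta-1,3-diene, via monosilyl enol ether 6 (not isolated)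
Conditions: Me3SiOTf (2.2 equiv), Et3N (2.5 equiv), Et2O, 0 °C to rt
Reagents that add atoms: trimethylsilyl trifluoromethanesulfonate, C[Si](C)(C)OS(=O)(=O)C(F)(F)F
Why: One-flask double O-silylation of a β-keto ester to a Chan-type 1,3-bis(silyloxy)diene; the first equivalent gives 6, the second silylates the ester carbonyl while the amine removes a proton from the aryloxy-bearing CH2. The moisture-sensitive diene is used crude.

Step 4
Reactants: 7 4-(3-bromo-4,5-dimethoxyphenoxy)-1-methoxy-1,3-bis(trimethylsilyloxy)buta-1,3-diene; 8 methyl 3-chloro-3-oxopropanoate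
Product: 10 dimethyl 4-(3-bromo-4,5-dimethoxyphenoxy)-3,5-dioxoheptanedioate, via silyl enol ether 9 (not isolated)
Conditions: CH2Cl2, −78 °C to rt; then dilute aq. HCl
Reagents that add atoms: none
Why: Mukaiyama-type C-acylation of a 1,3-bis(silyl enol ether) by an acid chloride, which is known to take place at the terminal carbon and to give 3,5-dioxo esters after desilylation. The neutral conditions leave the acidic methylene of 8 alone, and the aryloxy carbon becomes the central carbon of the triketide.

Step 5
Reactants: 10 dimethyl 4-(3-bromo-4,5-dimethoxyphenoxy)-3,5-dioxoheptanedioate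
Product: 12 methyl 3-(3-bromo-4,5-dimethoxyphenoxy)-2,4,6-trihydroxybenzoate, via cyclohexanetrione tautomer 11 (not isolated)
Conditions: NaOMe (4 equiv), MeOH, 0 °C to reflux; then aq. HCl
Reagents that add atoms: none
Why: Methoxide converts 10 into its polyanion, the ketoester methylene carbon C2 adds to the distal ester carbonyl C7 and methoxide leaves (intramolecular Claisen, that is Dieckmann, condensation), giving trione 11, which enolises to the aromatic benzoate 12. The closest known reaction type is the Claisen cyclisation of 3,5-dioxoheptanedioate-type triketide esters to phloroglucinol carboxylates, as in the classical malonate-based phloroglucinol synthesis. Ring A closes in a 6-(enolendo)-exo-trig mode, which is allowed. No stereocentre is formed, and the enolisable C4 of 10 becomes an sp2 ring carbon. The selectivity needed is C-acylation over O-acylation to a 4-hydroxypyran-2-one and over retro-Claisen cleavage of the central diketone. Lactonisation is reversible in methanolic methoxide whereas formation of the trihydroxybenzoate polyanion is an irreversible sink, and the acidic C4–H keeps the diketone in its enolate form, which methoxide does not attack. The mirror symmetry of 10 makes both possible closures (C2 to C7 or C6 to C1) give the same product. The aryl bromide and the aryl methyl ethers are inert to NaOMe.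

Step 6
Reactants: 12 methyl 3-(3-bromo-4,5-dimethoxyphenoxy)-2,4,6-trihydroxybenzoate
Product: 14 2-(3-bromo-4,5-dimethoxyphenoxy)benzene-1,3,5-triol, via trihydroxybenzoic acid 13 (not isolated)
Conditions: aq. NaOH (degassed), reflux, Ar; then HCl to pH 3, 60 °C
Reagents that add atoms: none
Why: Saponification followed by protodecarboxylation of the phloroglucinolcarboxylic acid 13, which loses CO2 on mild warming in weakly acidic water because ipso protonation of a phloroglucinol ring is easy. Exclusion of air protects the electron-rich triol.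

Step 7
Reactants: 14 2-(3-bromo-4,5-dimethoxyphenoxy)benzene-1,3,5-triol
Product: 15 1-bromo-2,3-dimethoxy-5-(2,4,6-trimethoxyphenoxy)benzene
Conditions: Me2SO4, K2CO3, acetone, reflux
Reagents that add atoms: dimethyl sulfate, COS(=O)(=O)OC
Why: Exhaustive Williamson O-methylation; dimethyl sulfate with K2CO3 in acetone is the standard way to turn phloroglucinols into their trimethyl ethers with little C-methylation.

Step 8
Reactants: 16 3,4,5-trimethoxyphenol; 1 3-bromo-4,5-dimethoxybenzaldehyde
Product: 17 3,4-dimethoxy-5-(3,4,5-trimethoxyphenoxy)benzaldehyde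
Conditions: CuI (10 mol%), N,N-dimethylglycine hydrochloride (30 mol%), Cs2CO3, 1,4-dioxane, 100 °C
Reagents that add atoms: none
Why: Ullmann-type copper-catalysed diaryl ether synthesis with an amino acid ligand; an unhindered electron-rich phenoxide meets a bromide that carries one ortho methoxy group and is activated by the meta formyl group. Non-enolisable aryl aldehydes tolerate carbonate in dioxane.

Step 9
Reactants: 17 3,4-dimethoxy-5-(3,4,5-trimethoxyphenoxy)benzaldehyde
Product: 19 3,4-dimethoxy-5-(3,4,5-trimethoxyphenoxy)phenol, via aryl formate 18 (not isolated)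
Conditions: mCPBA, CH2Cl2, rt; then K2CO3 (cat.), MeOH, rt
Reagents that add atoms: mCPBA (3-chloroperoxybenzoic acid), O=C(OO)c1cccc(Cl)c1
Why: Baeyer–Villiger oxidation (Dakin-type) as in step 1; the para methoxy group directs aryl migration and methanolysis of formate 18 unmasks the ring F hydroxyl at the carbon that must carry the next ether.

Step 10
Reactants: 19 3,4-dimethoxy-5-(3,4,5-trimethoxyphenoxy)phenol; 20 2-bromo-3,4,5-trimethoxybenzaldehyde
Product: 21 2-[3,4-dimethoxy-5-(3,4,5-trimethoxyphenoxy)phenoxy]-3,4,5-trimethoxybenzaldehyde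
Conditions: CuI (10 mol%), picolinic acid (20 mol%), K3PO4, DMSO, 90 °C
Reagents that add atoms: none
Why: Ullmann coupling at a bromide activated by an ortho formyl group (electron withdrawal and possible coordination to copper), the reaction type long used for 2-bromo-3,4,5-trialkoxybenzoyl compounds although the carbon is flanked on both sides. Phenol 19 has no ortho substituent.

Step 11
Reactants: 21 2-[3,4-dimethoxy-5-(3,4,5-trimethoxyphenoxy)phenoxy]-3,4,5-trimethoxybenzaldehyde
Product: 23 2-[3,4-dimethoxy-5-(3,4,5-trimethoxyphenoxy)phenoxy]-3,4,5-trimethoxyphenol, via aryl formate 22 (not isolated)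
Conditions: mCPBA, CH2Cl2, rt; then K2CO3 (cat.), MeOH, rt
Reagents that add atoms: mCPBA (3-chloroperoxybenzoic acid), O=C(OO)c1cccc(Cl)c1
Why: Baeyer–Villiger oxidation (Dakin-type); the ortho aryloxy and para methoxy groups make the ring the migrating group, and the formate is cleaved by methanolysis.

Step 12
Reactants: 23 2-[3,4-dimethoxy-5-(3,4,5-trimethoxyphenoxy)phenoxy]-3,4,5-trimethoxyphenol; 24 4-bromo-3,5-dimethoxybenzaldehyde
Product: 25 4-{2-[3,4-dimethoxy-5-(3,4,5-trimethoxyphenoxy)phenoxy]-3,4,5-trimethoxyphenoxy}-3,5-dimethoxybenzaldehyde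
Conditions: CuI (20 mol%), picolinic acid (40 mol%), K3PO4, DMSO, 110 °C
Reagents that add atoms: none
Why: Ullmann coupling under the conditions developed for hindered partners; the bromide of 24 lies between two methoxy groups but is activated by the para formyl group, and phenol 23 has one ortho aryloxy group. This is the most hindered ether-forming step of the route.

Step 13
Reactants: 25 4-{2-[3,4-dimethoxy-5-(3,4,5-trimethoxyphenoxy)phenoxy]-3,4,5-trimethoxyphenoxy}-3,5-dimethoxybenzaldehyde
Product: 27 4-{2-[3,4-dimethoxy-5-(3,4,5-trimethoxyphenoxy)phenoxy]-3,4,5-trimethoxyphenoxy}-3,5-dimethoxyphenol, via aryl formate 26 (not isolated)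
Conditions: mCPBA, CH2Cl2, rt; then K2CO3 (cat.), MeOH, rt
Reagents that add atoms: mCPBA (3-chloroperoxybenzoic acid), O=C(OO)c1cccc(Cl)c1
Why: Baeyer–Villiger oxidation (Dakin-type); the para aryloxy group favours aryl migration, and methanolysis of formate 26 frees the ring D hydroxyl, which has two ortho C–H neighbours.

Step 14
Reactants: 27 4-{2-[3,4-dimethoxy-5-(3,4,5-trimethoxyphenoxy)phenoxy]-3,4,5-trimethoxyphenoxy}-3,5-dimethoxyphenol; 20 2-bromo-3,4,5-trimethoxybenzaldehyde
Product: 28 2-(4-{2-[3,4-dimethoxy-5-(3,4,5-trimethoxyphenoxy)phenoxy]-3,4,5-trimethoxyphenoxy}-3,5-dimethoxyphenoxy)-3,4,5-trimethoxybenzaldehyde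
Conditions: CuI (10 mol%), picolinic acid (20 mol%), K3PO4, DMSO, 90 °C
Reagents that add atoms: none
Why: The same formyl-assisted Ullmann coupling as in step 10, again with an unhindered phenol; only ethers and one aldehyde are present, so nothing else competes.

Step 15
Reactants: 28 2-(4-{2-[3,4-dimethoxy-5-(3,4,5-trimethoxyphenoxy)phenoxy]-3,4,5-trimethoxyphenoxy}-3,5-dimethoxyphenoxy)-3,4,5-trimethoxybenzaldehyde
Product: 30 2-(4-{2-[3,4-dimethoxy-5-(3,4,5-trimethoxyphenoxy)phenoxy]-3,4,5-trimethoxyphenoxy}-3,5-dimethoxyphenoxy)-3,4,5-trimethoxyphenol, via aryl formate 29 (not isolated)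
Conditions: mCPBA, CH2Cl2, rt; then K2CO3 (cat.), MeOH, rt
Reagents that add atoms: mCPBA (3-chloroperoxybenzoic acid), O=C(OO)c1cccc(Cl)c1
Why: Baeyer–Villiger oxidation (Dakin-type) as in step 11; it delivers the ring C hydroxyl at C1, the position that joins ring B.

Step 16
Reactants: 30 2-(4-{2-[3,4-dimethoxy-5-(3,4,5-trimethoxyphenoxy)phenoxy]-3,4,5-trimethoxyphenoxy}-3,5-dimethoxyphenoxy)-3,4,5-trimethoxyphenol; 15 1-bromo-2,3-dimethoxy-5-(2,4,6-trimethoxyphenoxy)benzene
Product: 31 2-{3-[2-(4-{2-[3,4-dimethoxy-5-(3,4,5-trimethoxyphenoxy)phenoxy]-3,4,5-trimethoxyphenoxy}-3,5-dimethoxyphenoxy)-3,4,5-trimethoxyphenoxy]-4,5-dimethoxyphenoxy}-1,3,5-trimethoxybenzene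
Conditions: CuI (20 mol%), N,N-dimethylglycine hydrochloride (60 mol%), Cs2CO3, 1,4-dioxane, 105 °C
Reagents that add atoms: none
Why: Ullmann fragment coupling; the bromide of 15 has one ortho methoxy group and the phenol of 30 one ortho aryloxy group, and both partners otherwise carry only ethers. The easily made bromide 15 is used in slight excess.

Step 17
Reactants: 31 2-{3-[2-(4-{2-[3,4-dimethoxy-5-(3,4,5-trimethoxyphenoxy)phenoxy]-3,4,5-trimethoxyphenoxy}-3,5-dimethoxyphenoxy)-3,4,5-trimethoxyphenoxy]-4,5-dimethoxyphenoxy}-1,3,5-trimethoxybenzene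
Product: 32 2-{3-[2-(4-{2-[3,4-dihydroxy-5-(3,4,5-trihydroxyphenoxy)phenoxy]-3,4,5-trihydroxyphenoxy}-3,5-dihydroxyphenoxy)-3,4,5-trihydroxyphenoxy]-4,5-dihydroxyphenoxy}benzene-1,3,5-triol (CNP0137585.0)
Conditions: BBr3 (excess), CH2Cl2, −78 °C to rt; then MeOH, H2O; isolation under Ar
Reagents that add atoms: none
Why: Lewis-acid cleavage of aryl methyl ethers; boron binds the methoxy oxygen and bromide attacks the methyl carbon by SN2. The diaryl ether oxygens have no sp3 carbon to attack and should survive, so all eighteen hydroxyl groups are freed in one operation.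

## Compound list

1 | 3-bromo-4,5-dimethoxybenzaldehyde | COc1cc(C=O)cc(Br)c1OC | starting material
2 | 3-bromo-4,5-dimethoxyphenyl formate | COc1cc(OC=O)cc(Br)c1OC | intermediate
3 | 3-bromo-4,5-dimethoxyphenol | COc1cc(O)cc(Br)c1OC | intermediate
4 | methyl 4-chloro-3-oxobutanoate | COC(=O)CC(=O)CCl | starting material
5 | methyl 4-(3-bromo-4,5-dimethoxyphenoxy)-3-oxobutanoate | COC(=O)CC(=O)COc1cc(OC)c(OC)c(Br)c1 | intermediate
6 | methyl 4-(3-bromo-4,5-dimethoxyphenoxy)-3-(trimethylsilyloxy)but-2-enoate (double-bond isomers) | COC(=O)C=C(O[Si](C)(C)C)COc1cc(OC)c(OC)c(Br)c1 | intermediate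
7 | 4-(3-bromo-4,5-dimethoxyphenoxy)-1-methoxy-1,3-bis(trimethylsilyloxy)buta-1,3-diene (double-bond isomers) | COC(O[Si](C)(C)C)=CC(O[Si](C)(C)C)=COc1cc(OC)c(OC)c(Br)c1 | intermediate
8 | methyl 3-chloro-3-oxopropanoate (methyl malonyl chloride) | COC(=O)CC(Cl)=O | starting material
9 | dimethyl 4-(3-bromo-4,5-dimethoxyphenoxy)-5-oxo-3-(trimethylsilyloxy)hept-2-enedioate (racemic, double-bond isomers) | COC(=O)C=C(O[Si](C)(C)C)C(Oc1cc(OC)c(OC)c(Br)c1)C(=O)CC(=O)OC | intermediate
10 | dimethyl 4-(3-bromo-4,5-dimethoxyphenoxy)-3,5-dioxoheptanedioate (enolisable) | COC(=O)CC(=O)C(Oc1cc(OC)c(OC)c(Br)c1)C(=O)CC(=O)OC | intermediate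
11 | methyl 3-(3-bromo-4,5-dimethoxyphenoxy)-2,4,6-trioxocyclohexane-1-carboxylate (enolisable mixture) | COC(=O)C1C(=O)CC(=O)C(Oc2cc(OC)c(OC)c(Br)c2)C1=O | intermediate
12 | methyl 3-(3-bromo-4,5-dimethoxyphenoxy)-2,4,6-trihydroxybenzoate | COC(=O)c1c(O)cc(O)c(Oc2cc(OC)c(OC)c(Br)c2)c1O | intermediate
13 | 3-(3-bromo-4,5-dimethoxyphenoxy)-2,4,6-trihydroxybenzoic acid | OC(=O)c1c(O)cc(O)c(Oc2cc(OC)c(OC)c(Br)c2)c1O | intermediate
14 | 2-(3-bromo-4,5-dimethoxyphenoxy)benzene-1,3,5-triol | Oc1cc(O)c(Oc2cc(OC)c(OC)c(Br)c2)c(O)c1 | intermediate
15 | 1-bromo-2,3-dimethoxy-5-(2,4,6-trimethoxyphenoxy)benzene (AB bromide) | COc1cc(OC)c(Oc2cc(OC)c(OC)c(Br)c2)c(OC)c1 | intermediate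
16 | 3,4,5-trimethoxyphenol | COc1cc(O)cc(OC)c1OC | starting material
17 | 3,4-dimethoxy-5-(3,4,5-trimethoxyphenoxy)benzaldehyde (FG aldehyde) | COc1cc(C=O)cc(Oc2cc(OC)c(OC)c(OC)c2)c1OC | intermediate
18 | 3,4-dimethoxy-5-(3,4,5-trimethoxyphenoxy)phenyl formate | COc1cc(OC=O)cc(Oc2cc(OC)c(OC)c(OC)c2)c1OC | intermediate
19 | 3,4-dimethoxy-5-(3,4,5-trimethoxyphenoxy)phenol (FG phenol) | COc1cc(O)cc(Oc2cc(OC)c(OC)c(OC)c2)c1OC | intermediate
20 | 2-bromo-3,4,5-trimethoxybenzaldehyde | COc1cc(C=O)c(Br)c(OC)c1OC | starting material
21 | 2-[3,4-dimethoxy-5-(3,4,5-trimethoxyphenoxy)phenoxy]-3,4,5-trimethoxybenzaldehyde (EFG aldehyde) | O=Cc1cc(OC)c(OC)c(OC)c1Oc1cc(OC)c(OC)c(Oc2cc(OC)c(OC)c(OC)c2)c1 | intermediate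
22 | 2-[3,4-dimethoxy-5-(3,4,5-trimethoxyphenoxy)phenoxy]-3,4,5-trimethoxyphenyl formate | O=COc1cc(OC)c(OC)c(OC)c1Oc1cc(OC)c(OC)c(Oc2cc(OC)c(OC)c(OC)c2)c1 | intermediate
23 | 2-[3,4-dimethoxy-5-(3,4,5-trimethoxyphenoxy)phenoxy]-3,4,5-trimethoxyphenol (EFG phenol) | Oc1cc(OC)c(OC)c(OC)c1Oc1cc(OC)c(OC)c(Oc2cc(OC)c(OC)c(OC)c2)c1 | intermediate
24 | 4-bromo-3,5-dimethoxybenzaldehyde | COc1cc(C=O)cc(OC)c1Br | starting material
25 | 4-{2-[3,4-dimethoxy-5-(3,4,5-trimethoxyphenoxy)phenoxy]-3,4,5-trimethoxyphenoxy}-3,5-dimethoxybenzaldehyde (DEFG aldehyde) | O=Cc1cc(OC)c(Oc2cc(OC)c(OC)c(OC)c2Oc2cc(OC)c(OC)c(Oc3cc(OC)c(OC)c(OC)c3)c2)c(OC)c1 | intermediate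
26 | 4-{2-[3,4-dimethoxy-5-(3,4,5-trimethoxyphenoxy)phenoxy]-3,4,5-trimethoxyphenoxy}-3,5-dimethoxyphenyl formate | O=COc1cc(OC)c(Oc2cc(OC)c(OC)c(OC)c2Oc2cc(OC)c(OC)c(Oc3cc(OC)c(OC)c(OC)c3)c2)c(OC)c1 | intermediate
27 | 4-{2-[3,4-dimethoxy-5-(3,4,5-trimethoxyphenoxy)phenoxy]-3,4,5-trimethoxyphenoxy}-3,5-dimethoxyphenol (DEFG phenol) | Oc1cc(OC)c(Oc2cc(OC)c(OC)c(OC)c2Oc2cc(OC)c(OC)c(Oc3cc(OC)c(OC)c(OC)c3)c2)c(OC)c1 | intermediate
28 | 2-(4-{2-[3,4-dimethoxy-5-(3,4,5-trimethoxyphenoxy)phenoxy]-3,4,5-trimethoxyphenoxy}-3,5-dimethoxyphenoxy)-3,4,5-trimethoxybenzaldehyde (CDEFG aldehyde) | O=Cc1cc(OC)c(OC)c(OC)c1Oc1cc(OC)c(Oc2cc(OC)c(OC)c(OC)c2Oc2cc(OC)c(OC)c(Oc3cc(OC)c(OC)c(OC)c3)c2)c(OC)c1 | intermediate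
29 | 2-(4-{2-[3,4-dimethoxy-5-(3,4,5-trimethoxyphenoxy)phenoxy]-3,4,5-trimethoxyphenoxy}-3,5-dimethoxyphenoxy)-3,4,5-trimethoxyphenyl formate | O=COc1cc(OC)c(OC)c(OC)c1Oc1cc(OC)c(Oc2cc(OC)c(OC)c(OC)c2Oc2cc(OC)c(OC)c(Oc3cc(OC)c(OC)c(OC)c3)c2)c(OC)c1 | intermediate
30 | 2-(4-{2-[3,4-dimethoxy-5-(3,4,5-trimethoxyphenoxy)phenoxy]-3,4,5-trimethoxyphenoxy}-3,5-dimethoxyphenoxy)-3,4,5-trimethoxyphenol (CDEFG phenol) | Oc1cc(OC)c(OC)c(OC)c1Oc1cc(OC)c(Oc2cc(OC)c(OC)c(OC)c2Oc2cc(OC)c(OC)c(Oc3cc(OC)c(OC)c(OC)c3)c2)c(OC)c1 | intermediate
31 | 2-{3-[2-(4-{2-[3,4-dimethoxy-5-(3,4,5-trimethoxyphenoxy)phenoxy]-3,4,5-trimethoxyphenoxy}-3,5-dimethoxyphenoxy)-3,4,5-trimethoxyphenoxy]-4,5-dimethoxyphenoxy}-1,3,5-trimethoxybenzene (octadecamethyl ether of the target) | COc1cc(OC)c(Oc2cc(OC)c(OC)c(Oc3cc(OC)c(OC)c(OC)c3Oc3cc(OC)c(Oc4cc(OC)c(OC)c(OC)c4Oc4cc(OC)c(OC)c(Oc5cc(OC)c(OC)c(OC)c5)c4)c(OC)c3)c2)c(OC)c1 | intermediate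
32 | 2-{3-[2-(4-{2-[3,4-dihydroxy-5-(3,4,5-trihydroxyphenoxy)phenoxy]-3,4,5-trihydroxyphenoxy}-3,5-dihydroxyphenoxy)-3,4,5-trihydroxyphenoxy]-4,5-dihydroxyphenoxy}benzene-1,3,5-triol (CNP0137585.0) | Oc1cc(O)c(Oc2cc(O)c(O)c(Oc3cc(O)c(O)c(O)c3Oc3cc(O)c(Oc4cc(O)c(O)c(O)c4Oc4cc(O)c(O)c(Oc5cc(O)c(O)c(O)c5)c4)c(O)c3)c2)c(O)c1 | target

## Step count and risks

Total: 17 steps. Longest linear sequence: 10 steps (16 through steps 8 to 15, then steps 16 and 17). The AB branch (steps 1 to 7) joins at step 16.

**Step 5 (key step).** Ring closure may go through oxygen instead of carbon (lactonisation of an enol onto an ester). Methoxide may also cleave the central 2-aryloxy-1,3-diketone in a retro-Claisen fragmentation before the ring closes, because the aryloxy group stabilises the departing carbanion. The fallback gives up the de novo construction and attaches ring A as a preformed, masked ring. It sets out from phenol 3, which is coupled (CuI, picolinic acid, K3PO4, DMSO) with an excess of bromide 24 to 4-(3-bromo-4,5-dimethoxyphenoxy)-3,5-dimethoxybenzaldehyde F1. The 2,6-dimethoxy-4-formylphenyl group of 24 is a latent 2,4,6-trimethoxyphenyl group. Baeyer–Villiger oxidation with mCPBA gives 4-(3-bromo-4,5-dimethoxyphenoxy)-3,5-dimethoxyphenyl formate F2, which is methanolysed without isolation to 4-(3-bromo-4,5-dimethoxyphenoxy)-3,5-dimethoxyphenol F3. Methylation (MeI, K2CO3, DMF) gives 15, where the route is rejoined. The formyl-activated bromide of 24 should react before the unactivated bromide of 3, and the excess of 24 limits self-condensation.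

**Step 4.** The acid chloride may attack a silyloxy oxygen or the ester-flanked carbon of the diene instead of the aryloxy-bearing terminus, which is more hindered than in the unsubstituted diene; 8 may also be lost by ketene formation. The fallback reverses the order of acylation and ether formation and sets out from 8 and 3. Commercial 1-methoxy-1,3-bis(trimethylsilyloxy)buta-1,3-diene is acylated with 8 to dimethyl 3,5-dioxoheptanedioate F4. Its central, most acidic methylene is chlorinated with SO2Cl2 to dimethyl 4-chloro-3,5-dioxoheptanedioate F5. The chloride is displaced by the phenoxide of 3 (K2CO3, acetone), an SN2 reaction at a 2-chloro-1,3-diketone, to give 10, where the route is rejoined.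

**Step 12.** Copper insertion at a carbon between two methoxy groups may be too slow, so that reduction of the bromide and decomposition of the phenoxide at 110 °C overtake ether formation. The fallback changes the metal and the mechanism: it sets out from 23 and 24 and uses palladium-catalysed C–O cross-coupling (Pd(OAc)2, 2-(di-tert-butylphosphino)-2′,4′,6′-triisopropylbiphenyl, K3PO4, toluene, 100 °C). Here the bromide enters by oxidative addition to zerovalent palladium, which the para formyl group accelerates, and the bulky ligand drives reductive elimination of hindered ethers. It returns to the route at 25 and makes no new compound (F0).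

**Step 16.** With two large, electron-rich partners the coupling may stall, and protodebromination of 15 may consume the bromide at the temperature needed. The fallback replaces the halide coupling by an oxidative boronic acid coupling. It sets out from 15, which is converted by bromine–lithium exchange (n-BuLi, THF, −78 °C), B(OiPr)3 and acidic work-up into [2,3-dimethoxy-5-(2,4,6-trimethoxyphenoxy)phenyl]boronic acid F6. This is joined to 30 by Chan–Lam–Evans coupling (Cu(OAc)2, pyridine, 4 Å molecular sieves, CH2Cl2, air, rt) to give 31, where the route is rejoined.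

**Step 17.** Cleavage of eighteen methyl ethers may stop short, leaving partly methylated material, and the free polyphenol may be lost by air oxidation during chromatography. The fallback adds a derivatise–purify–release sequence and sets out from 31. After the BBr3 treatment the crude product is acetylated (Ac2O, pyridine) to the octadecaacetate of the target, F7, a stable compound that can be separated on silica from species still carrying methoxy groups (these are resubmitted to BBr3). Acid-catalysed methanolysis (HCl in MeOH, rt, Ar) then releases 32 without any phenoxide being formed.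

## Further compounds

F1 | step 5 | 4-(3-bromo-4,5-dimethoxyphenoxy)-3,5-dimethoxybenzaldehyde | O=Cc1cc(OC)c(Oc2cc(OC)c(OC)c(Br)c2)c(OC)c1
F2 | step 5 | 4-(3-bromo-4,5-dimethoxyphenoxy)-3,5-dimethoxyphenyl formate | O=COc1cc(OC)c(Oc2cc(OC)c(OC)c(Br)c2)c(OC)c1
F3 | step 5 | 4-(3-bromo-4,5-dimethoxyphenoxy)-3,5-dimethoxyphenol | Oc1cc(OC)c(Oc2cc(OC)c(OC)c(Br)c2)c(OC)c1
F4 | step 4 | dimethyl 3,5-dioxoheptanedioate | COC(=O)CC(=O)CC(=O)CC(=O)OC
F5 | step 4 | dimethyl 4-chloro-3,5-dioxoheptanedioate (enolisable) | COC(=O)CC(=O)C(Cl)C(=O)CC(=O)OC
F0 | step 12 | none | none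
F6 | step 16 | [2,3-dimethoxy-5-(2,4,6-trimethoxyphenoxy)phenyl]boronic acid | COc1cc(OC)c(Oc2cc(OC)c(OC)c(B(O)O)c2)c(OC)c1
F7 | step 17 | octadecaacetate of 32 | CC(=O)Oc1cc(OC(C)=O)c(Oc2cc(OC(C)=O)c(OC(C)=O)c(Oc3cc(OC(C)=O)c(OC(C)=O)c(OC(C)=O)c3Oc3cc(OC(C)=O)c(Oc4cc(OC(C)=O)c(OC(C)=O)c(OC(C)=O)c4Oc4cc(OC(C)=O)c(OC(C)=O)c(Oc5cc(OC(C)=O)c(OC(C)=O)c(OC(C)=O)c5)c4)c(OC(C)=O)c3)c2)c(OC(C)=O)c1
A1 | alternative 1 | (η5-cyclopentadienyl)(η6-1,2-dichloro-3,4,5-trimethoxybenzene)ruthenium hexafluorophosphate | COc1cc(Cl)c(Cl)c(OC)c1OC.[Ru+2].c1cc[cH-]c1.F[P-](F)(F)(F)(F)F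
A2 | alternative 1 | 2,3-dimethoxy-5-(2,4,6-trimethoxyphenoxy)phenol (AB phenol) | COc1cc(OC)c(Oc2cc(OC)c(OC)c(O)c2)c(OC)c1
A3 | alternative 1 | 4-(benzyloxy)-3,5-dimethoxyphenol | COc1cc(O)cc(OC)c1OCc1ccccc1
A4 | alternative 1 | CpRu hexafluorophosphate complex of the ABCD tetramer (ring C bound to ruthenium) | COc1cc(OC)c(Oc2cc(OC)c(OC)c(Oc3cc(OC)c(OC)c(OC)c3Oc3cc(OC)c(OCc4ccccc4)c(OC)c3)c2)c(OC)c1.[Ru+2].c1cc[cH-]c1.F[P-](F)(F)(F)(F)F
A5 | alternative 2 | 2-[3,4-dimethoxy-5-(3,4,5-trimethoxyphenoxy)phenoxy]-3,4-dimethoxy-4-(1-methoxyethenyl)cyclobut-2-en-1-one (racemic) | COC(=C)C1(OC)C(OC)=C(Oc2cc(OC)c(OC)c(Oc3cc(OC)c(OC)c(OC)c3)c2)C1=O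
A6 | alternative 2 | 2-[3,4-dimethoxy-5-(3,4,5-trimethoxyphenoxy)phenoxy]-3,4,5-trimethoxyphenol (EFG phenol, identical with 23) | Oc1cc(OC)c(OC)c(OC)c1Oc1cc(OC)c(OC)c(Oc2cc(OC)c(OC)c(OC)c2)c1
A7 | alternative 3 | pentacarbonyl[(2E)-3-ethoxy-1-(2,4,6-trimethoxyphenoxy)prop-2-en-1-ylidene]chromium | CCO/C=C/C(Oc1c(OC)cc(OC)cc1OC)=[Cr](=C=O)(=C=O)(=C=O)(=C=O)=C=O
A8 | alternative 3 | 2-(benzyloxy)-1-(ethynyloxy)-3,4,5-trimethoxybenzene | C#COc1cc(OC)c(OC)c(OC)c1OCc1ccccc1
A9 | alternative 3 | 2-[2-(benzyloxy)-3,4,5-trimethoxyphenoxy]-6-ethoxy-4-(2,4,6-trimethoxyphenoxy)phenol (ABC phenol) | COc1cc(OC)c(Oc2cc(OCC)c(O)c(Oc3cc(OC)c(OC)c(OC)c3OCc3ccccc3)c2)c(OC)c1
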